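The numbers in the tables were computed with made-up constants; the scatter is artificial.

Count turnovers.

| setting | blue | teal | red | flask |
|---|---|---|---|---|
| left-handed substrate | 6.7 mM | 15 mM | 10 mM | 10 mM |
| right-handed substrate | 6.7 mM | 15 mM | 10 mM | 10 mM |
| gas | 1.5 mM (held) | 1.5 mM (held) | 1.5 mM (held) | 1.5 mM (held) |
| free catalyst | 20 µM | 20 µM | 40 µM | 20 µM |
| racemization catalyst | 0.42 mM | 0.42 mM | 0.42 mM | 0.42 mM |
| remark | run made earlier | run made earlier | run made earlier |  |
| time |  |  |  | 6.0 h |

- blue (time / h: left-handed product / %, right-handed product / %): 1.33: 6.7, 3.7; 2.50: 6.6, 3.4; 4.00: 6.7, 4.1; 5.00: 6.4, 4.0; 6.00: 6.3, 3.7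
- teal (time / h: left-handed product / %, right-handed product / %): 0.500: 6.6, 4.0; 0.833: 6.0, 4.2; 1.50: 6.0, 4.0; 3.00: 6.3, 4.2; 6.00: 6.5, 3.2
- red (time / h: left-handed product / %, right-handed product / %): 0.500: 11.9, 7.5; 0.833: 12.4, 6.8; 1.50: 11.9, 7.0; 3.00: 13.2, 7.1; 6.00: 12.2, 7.0

(standard deviation of a reading: 0.3 percentage points)

- free catalyst is single-handed; left-handed substrate and right-handed substrate are mirror images of each other, charged as a racemate, each of them at the stated concentration
- at the start none of reagent is dissolved
- candidate steps: reagent + free catalyst + left-handed substrate -> free catalyst + left-handed product; reagent + free catalyst + right-handed substrate -> free catalyst + right-handed product; left-handed substrate + racemization catalyst <-> right-handed substrate + racemization catalyst; gas <-> reagent; free catalyst -> spent catalyst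
- an excess is the difference of the two amounts in percent of their sum
- an excess is below zero if the other one leads

1. excess of left-handed product over right-handed product in the product at 8.0 min
2. excess of left-handed product over right-handed product in the product at 6.0 h
3. part of the left-handed substrate and right-handed substrate charged together that has reacted at 6.0 h

1. The products showed no steady rise in any run, so I took the mean of the five readings of both products as the plateau conversion x, the share of both substrates together that had reacted: 10.3% in blue, 10.2% in teal and 19.4% in red.

2. I turned these into the turnover number N, product formed per free catalyst charged: 69.1 in blue and 153 in teal. With equal catalyst, N grew by 2.21 while the substrate grew by 2.24, so N followed the substrate.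

3. N per mM of both substrates is x divided by the catalyst charge cC, which read 5.16 mM⁻¹ in blue and 5.10 mM⁻¹ in teal. Their mean put the flask at 10.3%.

4. That proportion was the weak link: from blue it asked 20.6% of red, and red read less than that, at 19.4%, a gap beyond the scatter. Substrate falls during a run, so I counted on what remained. Blue gave 5.45 mM⁻¹, teal 5.38 mM⁻¹ and red 5.39 mM⁻¹, with mean 5.41 mM⁻¹. This is the turnover allowance τ = ln(charged/left)/cC.

5. For the flask, τ gave a conversion of 10.2%, or 102 turnovers per catalyst.

The forecast, holding that “the catalyst dies early and later time adds nothing”, gave an early excess of 27% (23% to 31%), a late excess of 25.5% (23.5% to 27.5%) and a conversion of 10.2% (9.7% to 10.7%).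

The flask gave an early excess of 26.8%, a late excess of 26.8% and a conversion of 10.4%.

    reagent + free catalyst + left-handed substrate → free catalyst + left-handed product (k = 5.80 × 10⁵ M⁻² min⁻¹)
    reagent + free catalyst + right-handed substrate → free catalyst + right-handed product (k = 3.30 × 10⁵ M⁻² min⁻¹)
    left-handed substrate + racemization catalyst ⇌ right-handed substrate + racemization catalyst, rate k3*[racemization catalyst]*[left-handed substrate] forward; the back reaction follows from the equilibrium constant (k = 140 M⁻¹ min⁻¹)
    gas ⇌ reagent, rate k4*(csat - [reagent]) (kL = 5.60 min⁻¹)
    free catalyst → spent catalyst (k = 0.120 min⁻¹)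

The conversion of free catalyst into spent catalyst is the main reason the flask stopped at 10.4%: with that step struck out, the same flask reached 99.2%. The flask's own conversion puts τ at 5.47 mM⁻¹. Carried to a neighbour flask charged with 0.034 mM of free catalyst, the mean τ of the three runs, 5.41 mM⁻¹, reckons 16.8%, and the neighbour flask reacted 16.8%.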